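**Retrosynthetic overview**
1. Petrosin A is meso. The last step is a twofold 1,4-hydride reduction of a macrocyclic bis-enaminone, with base equilibration setting C3/C3' and confirming C1/C1'.
2. The 16-membered ring is closed by ring-closing metathesis (C1-allyl of half A with C9'-butenyl of half B). Before that, the two mirror-image bicyclic enaminones are joined by C1'-alkylation (enolate of half B with the allylic bromide of half A).
3. In each half, ring A comes from amide-acetal aza-annulation of a trans-2,3-disubstituted piperidine, and ring B from Staudinger reduction and intramolecular aza-Michael addition of an azido enone.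
4. The azido enone comes from enone cross-metathesis on a vinyl-branched C9 stereocentre, set by Cu-catalysed asymmetric allylic alkylation (enantiomeric ligands give the two halves).
5. Ring order: ring B, then ring A (in each half), then the macrocycle.

Assumption: the SMILES given is centrosymmetric (one half 1R,3R,9S,9aS, the other 1S,3S,9R,9aR), so petrosin A is the meso, achiral diastereomer; "single enantiomer" is read as "this single meso diastereomer", built from two mirror-image halves.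

Conventions: each half is numbered as a quinolizine (C1–C4, N5, C6–C9, C9a); primed locants belong to half B. Series A (6–17) gives half A, series B (18–27) gives half B. Which Taniaphos enantiomer gives 6 and which gives 18 is confirmed on the first run; exchanging them only exchanges the two mirror-image series and gives the same meso product. Any minor enantiomer of a half ends up in diastereomeric (non-meso) dimers, removed by chromatography after step 18.

**Step 1**
Reactants: 1 5-chloropent-1-ene; 2 (E)-1,4-dibromobut-2-ene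
Product: 3 (E)-1-bromo-6-chlorohex-2-ene
Conditions: 2 (3 equiv), second-generation Hoveyda–Grubbs catalyst (2 mol%), CH2Cl2, 40 °C; distillation
Reagents that add atoms: none
Why: Olefin cross-metathesis of an unhindered terminal alkene with excess symmetrical allylic dibromide gives the (E)-allylic bromide (E favoured) with allyl bromide as the only co-product; no stereocentre is formed.

**Step 2**
Reactants: 4 2-(2-bromoethyl)-1,3-dioxolane
Product: 5 [2-(1,3-dioxolan-2-yl)ethyl]magnesium bromide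
Conditions: Mg turnings (1.3 equiv), I2 (cat.), THF, 20–25 °C; titrated stock solution for steps 3 and 11
Reagents that add atoms: magnesium, [Mg]
Why: Grignard formation by insertion of Mg into the C–Br bond, kept below 30 °C because this acetal Grignard reagent is thermally labile; no stereocentre.

**Step 3**
Reactants: 3 (E)-1-bromo-6-chlorohex-2-ene; 5 [2-(1,3-dioxolan-2-yl)ethyl]magnesium bromide
Product: 6 2-[(3S)-6-chloro-3-ethenylhexyl]-1,3-dioxolane
Conditions: CuBr·SMe2 (5 mol%), (S,S)-Taniaphos (6 mol%), CH2Cl2, −78 °C, 5 (1.3 equiv) added over 2 h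
Reagents that add atoms: none
Why: Copper-catalysed asymmetric allylic alkylation (SN2' delivery of the alkyl group to the γ-carbon of the allylic bromide) creates the future C9 stereocentre under ligand control, while the primary chloride and the acetal are inert at −78 °C.

**Step 4**
Reactants: 6 2-[(3S)-6-chloro-3-ethenylhexyl]-1,3-dioxolane
Product: 7 2-[(3R)-6-azido-3-ethenylhexyl]-1,3-dioxolane
Conditions: NaN3 (1.5 equiv), NaI (0.1 equiv), DMF, 60 °C
Reagents that add atoms: sodium azide, [Na+].[N-]=[N+]=[N-]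
Why: SN2 displacement of the primary chloride (iodide-assisted) installs the nitrogen; the stereocentre is untouched (S becomes R only through changed CIP priorities).

**Step 5**
Reactants: 7 2-[(3R)-6-azido-3-ethenylhexyl]-1,3-dioxolane; 8 pent-1-en-3-one
Product: 9 (4E,6R)-6-(3-azidopropyl)-8-(1,3-dioxolan-2-yl)oct-4-en-3-one
Conditions: 8 (3 equiv), second-generation Hoveyda–Grubbs catalyst (5 mol%), CH2Cl2, 40 °C
Reagents that add atoms: none
Why: Cross-metathesis of the terminal alkene with an electron-poor vinyl ketone selectively gives the (E)-enone cross product and leaves azide and acetal alone; the stereocentre is not involved.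

**Step 6**
Reactants: 9 (4E,6R)-6-(3-azidopropyl)-8-(1,3-dioxolan-2-yl)oct-4-en-3-one
Product: 12 1-{(2R,3R)-3-[2-(1,3-dioxolan-2-yl)ethyl]piperidin-2-yl}butan-2-one, via iminophosphorane 10 (not isolated), via amino enone 11 (not isolated)
Conditions: PPh3 (1.2 equiv), THF, rt; H2O, 50 °C; then K2CO3 (0.2 equiv), MeOH, rt
Reagents that add atoms: none
Why: Staudinger reduction frees the primary amine, which closes ring B by reversible 6-exo-trig intramolecular aza-Michael addition, so C9a (piperidine C2) equilibrates to the diequatorial trans isomer relative to the fixed C9 (piperidine C3).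

**Step 7**
Reactants: 12 1-{(2R,3R)-3-[2-(1,3-dioxolan-2-yl)ethyl]piperidin-2-yl}butan-2-one
Product: 14 (9R,9aR)-9-[2-(1,3-dioxolan-2-yl)ethyl]-3-methyl-1,6,7,8,9,9a-hexahydro-2H-quinolizin-2-one, via dimethylamino adduct 13 (not isolated)
Conditions: Me2NCH(OMe)2 (3 equiv), toluene, 100 °C
Reagents that add atoms: N,N-dimethylformamide dimethyl acetal, COC(OC)N(C)C
Why: Amide-acetal aza-annulation (N-aminomethylenation, intramolecular Mannich attack through the ethyl-side α-carbon as the only six-membered closure, then E1cB loss of Me2NH) builds ring A as a vinylogous amide with C4 from the reagent; C9 and C9a are not touched.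

**Step 8**
Reactants: 14 (9R,9aR)-9-[2-(1,3-dioxolan-2-yl)ethyl]-3-methyl-1,6,7,8,9,9a-hexahydro-2H-quinolizin-2-one
Product: 15 3-[(9R,9aR)-3-methyl-2-oxo-1,6,7,8,9,9a-hexahydro-2H-quinolizin-9-yl]propanal
Conditions: 1 M HCl, THF, rt; NaHCO3 work-up
Reagents that add atoms: water, O
Why: Acid-catalysed acetal hydrolysis; the vinylogous amide survives dilute acid and its nucleophilic carbon (C3) is blocked by the methyl group, so the aldehyde does not cyclise.

**Step 9**
Reactants: 15 3-[(9R,9aR)-3-methyl-2-oxo-1,6,7,8,9,9a-hexahydro-2H-quinolizin-9-yl]propanal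
Product: 16 (9S,9aR)-9-(but-3-en-1-yl)-3-methyl-1,6,7,8,9,9a-hexahydro-2H-quinolizin-2-one
Conditions: MePPh3Br (1.5 equiv), KOt-Bu (1.4 equiv), THF, 0 °C → rt
Reagents that add atoms: methyltriphenylphosphonium bromide, C[P+](c1ccccc1)(c1ccccc1)c1ccccc1.[Br-]
Why: Wittig methylenation of the aldehyde; the ylide does not attack the much less electrophilic vinylogous amide carbonyl, and no stereocentre changes (the C9 descriptor changes through CIP priorities only).

**Step 10**
Reactants: 16 (9S,9aR)-9-(but-3-en-1-yl)-3-methyl-1,6,7,8,9,9a-hexahydro-2H-quinolizin-2-one; 2 (E)-1,4-dibromobut-2-ene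
Product: 17 (9S,9aR)-9-[(3E)-5-bromopent-3-en-1-yl]-3-methyl-1,6,7,8,9,9a-hexahydro-2H-quinolizin-2-one
Conditions: 2 (4 equiv), second-generation Hoveyda–Grubbs catalyst (5 mol%), CH2Cl2, 40 °C; used at once
Reagents that add atoms: none
Why: Cross-metathesis turns the butenyl terminus into the (E)-allylic bromide; the push–pull trisubstituted enaminone C=C is inert to the ruthenium carbene and the vinylogous amide nitrogen is too weakly nucleophilic to quaternise.

**Step 11**
Reactants: 3 (E)-1-bromo-6-chlorohex-2-ene; 5 [2-(1,3-dioxolan-2-yl)ethyl]magnesium bromide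
Product: 18 2-[(3R)-6-chloro-3-ethenylhexyl]-1,3-dioxolane
Conditions: CuBr·SMe2 (5 mol%), (R,R)-Taniaphos (6 mol%), CH2Cl2, −78 °C, 5 (1.3 equiv) added over 2 h
Reagents that add atoms: none
Why: The same copper-catalysed asymmetric allylic alkylation (SN2') as step 3 with the enantiomeric ligand sets the mirror-image C9' stereocentre.

**Step 12**
Reactants: 18 2-[(3R)-6-chloro-3-ethenylhexyl]-1,3-dioxolane
Product: 19 2-[(3S)-6-azido-3-ethenylhexyl]-1,3-dioxolane
Conditions: NaN3 (1.5 equiv), NaI (0.1 equiv), DMF, 60 °C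
Reagents that add atoms: sodium azide, [Na+].[N-]=[N+]=[N-]
Why: SN2 azide displacement of the primary chloride as in step 4; the stereocentre is untouched.

**Step 13**
Reactants: 19 2-[(3S)-6-azido-3-ethenylhexyl]-1,3-dioxolane; 8 pent-1-en-3-one
Product: 20 (4E,6S)-6-(3-azidopropyl)-8-(1,3-dioxolan-2-yl)oct-4-en-3-one
Conditions: 8 (3 equiv), second-generation Hoveyda–Grubbs catalyst (5 mol%), CH2Cl2, 40 °C
Reagents that add atoms: none
Why: (E)-selective enone cross-metathesis as in step 5; the stereocentre is not involved.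

**Step 14**
Reactants: 20 (4E,6S)-6-(3-azidopropyl)-8-(1,3-dioxolan-2-yl)oct-4-en-3-one
Product: 23 1-{(2S,3S)-3-[2-(1,3-dioxolan-2-yl)ethyl]piperidin-2-yl}butan-2-one, via iminophosphorane 21 (not isolated), via amino enone 22 (not isolated)
Conditions: PPh3 (1.2 equiv), THF, rt; H2O, 50 °C; then K2CO3 (0.2 equiv), MeOH, rt
Reagents that add atoms: none
Why: Staudinger reduction and reversible 6-exo-trig intramolecular aza-Michael addition as in step 6 give the thermodynamic trans piperidine, setting C9a'.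

**Step 15**
Reactants: 23 1-{(2S,3S)-3-[2-(1,3-dioxolan-2-yl)ethyl]piperidin-2-yl}butan-2-one
Product: 25 (9S,9aS)-9-[2-(1,3-dioxolan-2-yl)ethyl]-3-methyl-1,6,7,8,9,9a-hexahydro-2H-quinolizin-2-one, via dimethylamino adduct 24 (not isolated)
Conditions: Me2NCH(OMe)2 (3 equiv), toluene, 100 °C
Reagents that add atoms: N,N-dimethylformamide dimethyl acetal, COC(OC)N(C)C
Why: Amide-acetal aza-annulation (intramolecular Mannich closure and E1cB loss of Me2NH) as in step 7 forms ring A of half B without touching its stereocentres.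

**Step 16**
Reactants: 25 (9S,9aS)-9-[2-(1,3-dioxolan-2-yl)ethyl]-3-methyl-1,6,7,8,9,9a-hexahydro-2H-quinolizin-2-one
Product: 26 3-[(9S,9aS)-3-methyl-2-oxo-1,6,7,8,9,9a-hexahydro-2H-quinolizin-9-yl]propanal
Conditions: 1 M HCl, THF, rt; NaHCO3 work-up
Reagents that add atoms: water, O
Why: Acid-catalysed acetal hydrolysis as in step 8; the vinylogous amide is stable to dilute acid.

**Step 17**
Reactants: 26 3-[(9S,9aS)-3-methyl-2-oxo-1,6,7,8,9,9a-hexahydro-2H-quinolizin-9-yl]propanal
Product: 27 (9R,9aS)-9-(but-3-en-1-yl)-3-methyl-1,6,7,8,9,9a-hexahydro-2H-quinolizin-2-one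
Conditions: MePPh3Br (1.5 equiv), KOt-Bu (1.4 equiv), THF, 0 °C → rt
Reagents that add atoms: methyltriphenylphosphonium bromide, C[P+](c1ccccc1)(c1ccccc1)c1ccccc1.[Br-]
Why: Wittig methylenation as in step 9 gives the butenyl terminus needed for the ring closure; stereocentres are unchanged.

**Step 18**
Reactants: 27 (9R,9aS)-9-(but-3-en-1-yl)-3-methyl-1,6,7,8,9,9a-hexahydro-2H-quinolizin-2-one; 17 (9S,9aR)-9-[(3E)-5-bromopent-3-en-1-yl]-3-methyl-1,6,7,8,9,9a-hexahydro-2H-quinolizin-2-one
Product: 29 (1S,9R,9aR)-9-(but-3-en-1-yl)-3-methyl-1-{(2E)-5-[(9S,9aR)-3-methyl-2-oxo-1,6,7,8,9,9a-hexahydro-2H-quinolizin-9-yl]pent-2-en-1-yl}-1,6,7,8,9,9a-hexahydro-2H-quinolizin-2-one, via lithium enolate 28 (not isolated)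
Conditions: LiN(i-Pr)2 (1.05 equiv), THF, −78 °C; then 17 (1.05 equiv), DMPU, −78 → −40 °C; aq NH4Cl
Reagents that add atoms: none
Why: α'-Deprotonation of the vinylogous amide (C1' is its only acidic site) and SN2 alkylation by the allylic bromide join the two mirror-image halves; the electrophile enters axially, anti to H9a', so the new chain is trans to H9a' (1'S), which is also the thermodynamic orientation.

**Step 19**
Reactants: 29 (coupled bis-enaminone, see step 18); 30 3-bromoprop-1-ene (allyl bromide)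
Product: 32 (1S,9R,9aR)-9-(but-3-en-1-yl)-3-methyl-1-{(2E)-5-[(1R,9S,9aS)-3-methyl-2-oxo-1-(prop-2-en-1-yl)-1,6,7,8,9,9a-hexahydro-2H-quinolizin-9-yl]pent-2-en-1-yl}-1,6,7,8,9,9a-hexahydro-2H-quinolizin-2-one, via lithium enolate 31 (not isolated)
Conditions: LiN(i-Pr)2 (1.1 equiv), THF, −78 °C; 30 (3 equiv), −78 → −40 °C
Reagents that add atoms: none
Why: Kinetic deprotonation occurs at the only α'-CH2 left (C1 of half A; the tertiary C1'–H of half B is hindered), and axial enolate allylation anti to H9a sets C1 (1R).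

**Step 20**
Reactants: 32 (allylated bis-enaminone, see step 19)
Product: 33 (1R,9S,9aS,1'S,9'R,9a'R)-3,4,3',4'-tetradehydropetrosin A bearing an (E)-CH=CH in each bridge (each bridge is C1–CH2–CH=CH–CH2–CH2–C9 of the other half)
Conditions: second-generation Grubbs catalyst (10 mol% in two portions), CH2Cl2 (1 mM), 40 °C
Reagents that add atoms: none
Why: Ring-closing metathesis of the two terminal alkenes (allyl on C1 of half A, butenyl on C9' of half B) closes the 16-membered ring with loss of ethene; no stereocentre is formed and the E/Z ratio of the new alkene is irrelevant.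

**Step 21**
Reactants: 33 (macrocyclic bis-enaminone diene, see step 20)
Product: 34 (1R,9S,9aS,1'S,9'R,9a'R)-3,4,3',4'-tetradehydropetrosin A (macrocyclic bis-enaminone with two pentamethylene bridges)
Conditions: H2 (1 atm), Pd/C (10%), EtOAc, rt
Reagents that add atoms: none
Why: Heterogeneous hydrogenation saturates both disubstituted bridge alkenes, whereas the vinylogous amide C=C bonds resist reduction under neutral conditions (partial reduction there would be harmless).

**Step 22**
Reactants: 34 (saturated macrocyclic bis-enaminone, see step 21)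
Product: 36 petrosin A (1R,3R,9S,9aS,1'S,3'S,9'R,9a'R; meso), via bis(lithium enolate) 35 (not isolated)
Conditions: LiBH(s-Bu)3 (2.2 equiv), THF, −78 → −40 °C; MeOH, −78 °C → rt, 3 h; aq NH4Cl
Reagents that add atoms: none
Why: Conjugate (1,4) hydride addition to both vinylogous amides gives the bis-enolate, and protonation followed by LiOMe-mediated enolisation equilibrates C3/C3' to equatorial methyl while C1/C1' keep the axial bridge (no peri clash with the equatorial C9 chain), under conditions too mild for retro-Mannich epimerisation at C9a.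

**Compound list**
1 | 5-chloropent-1-ene | C=CCCCCl | starting material
2 | (E)-1,4-dibromobut-2-ene | BrC/C=C/CBr | starting material
3 | (E)-1-bromo-6-chlorohex-2-ene | ClCCC/C=C/CBr | intermediate
4 | 2-(2-bromoethyl)-1,3-dioxolane | BrCCC1OCCO1 | starting material
5 | [2-(1,3-dioxolan-2-yl)ethyl]magnesium bromide | Br[Mg]CCC1OCCO1 | intermediate
6 | 2-[(3S)-6-chloro-3-ethenylhexyl]-1,3-dioxolane | ClCCC[C@@H](C=C)CCC1OCCO1 | intermediate
7 | 2-[(3R)-6-azido-3-ethenylhexyl]-1,3-dioxolane | [N-]=[N+]=NCCC[C@@H](C=C)CCC1OCCO1 | intermediate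
8 | pent-1-en-3-one | CCC(=O)C=C | starting material
9 | (4E,6R)-6-(3-azidopropyl)-8-(1,3-dioxolan-2-yl)oct-4-en-3-one | CCC(=O)/C=C/[C@H](CCCN=[N+]=[N-])CCC1OCCO1 | intermediate
10 | (4E,6R)-8-(1,3-dioxolan-2-yl)-6-{3-[(triphenylphosphoranylidene)amino]propyl}oct-4-en-3-one | CCC(=O)/C=C/[C@H](CCCN=P(c1ccccc1)(c1ccccc1)c1ccccc1)CCC1OCCO1 | intermediate
11 | (4E,6R)-6-(3-aminopropyl)-8-(1,3-dioxolan-2-yl)oct-4-en-3-one | CCC(=O)/C=C/[C@H](CCCN)CCC1OCCO1 | intermediate
12 | 1-{(2R,3R)-3-[2-(1,3-dioxolan-2-yl)ethyl]piperidin-2-yl}butan-2-one | CCC(=O)C[C@H]1NCCC[C@@H]1CCC2OCCO2 | intermediate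
13 | (9R,9aR)-4-(dimethylamino)-9-[2-(1,3-dioxolan-2-yl)ethyl]-3-methyloctahydro-2H-quinolizin-2-one (C3/C4 epimers) | CC1C(N(C)C)N2CCC[C@H](CCC3OCCO3)[C@H]2CC1=O | intermediate
14 | (9R,9aR)-9-[2-(1,3-dioxolan-2-yl)ethyl]-3-methyl-1,6,7,8,9,9a-hexahydro-2H-quinolizin-2-one | CC1=CN2CCC[C@H](CCC3OCCO3)[C@H]2CC1=O | intermediate
15 | 3-[(9R,9aR)-3-methyl-2-oxo-1,6,7,8,9,9a-hexahydro-2H-quinolizin-9-yl]propanal | CC1=CN2CCC[C@H](CCC=O)[C@H]2CC1=O | intermediate
16 | (9S,9aR)-9-(but-3-en-1-yl)-3-methyl-1,6,7,8,9,9a-hexahydro-2H-quinolizin-2-one | CC1=CN2CCC[C@H](CCC=C)[C@H]2CC1=O | intermediate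
17 | (9S,9aR)-9-[(3E)-5-bromopent-3-en-1-yl]-3-methyl-1,6,7,8,9,9a-hexahydro-2H-quinolizin-2-one | CC1=CN2CCC[C@H](CC/C=C/CBr)[C@H]2CC1=O | intermediate
18 | 2-[(3R)-6-chloro-3-ethenylhexyl]-1,3-dioxolane | ClCCC[C@H](C=C)CCC1OCCO1 | intermediate
19 | 2-[(3S)-6-azido-3-ethenylhexyl]-1,3-dioxolane | [N-]=[N+]=NCCC[C@H](C=C)CCC1OCCO1 | intermediate
20 | (4E,6S)-6-(3-azidopropyl)-8-(1,3-dioxolan-2-yl)oct-4-en-3-one | CCC(=O)/C=C/[C@@H](CCCN=[N+]=[N-])CCC1OCCO1 | intermediate
21 | (4E,6S)-8-(1,3-dioxolan-2-yl)-6-{3-[(triphenylphosphoranylidene)amino]propyl}oct-4-en-3-one | CCC(=O)/C=C/[C@@H](CCCN=P(c1ccccc1)(c1ccccc1)c1ccccc1)CCC1OCCO1 | intermediate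
22 | (4E,6S)-6-(3-aminopropyl)-8-(1,3-dioxolan-2-yl)oct-4-en-3-one | CCC(=O)/C=C/[C@@H](CCCN)CCC1OCCO1 | intermediate
23 | 1-{(2S,3S)-3-[2-(1,3-dioxolan-2-yl)ethyl]piperidin-2-yl}butan-2-one | CCC(=O)C[C@@H]1NCCC[C@H]1CCC2OCCO2 | intermediate
24 | (9S,9aS)-4-(dimethylamino)-9-[2-(1,3-dioxolan-2-yl)ethyl]-3-methyloctahydro-2H-quinolizin-2-one (C3/C4 epimers) | CC1C(N(C)C)N2CCC[C@@H](CCC3OCCO3)[C@@H]2CC1=O | intermediate
25 | (9S,9aS)-9-[2-(1,3-dioxolan-2-yl)ethyl]-3-methyl-1,6,7,8,9,9a-hexahydro-2H-quinolizin-2-one | CC1=CN2CCC[C@@H](CCC3OCCO3)[C@@H]2CC1=O | intermediate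
26 | 3-[(9S,9aS)-3-methyl-2-oxo-1,6,7,8,9,9a-hexahydro-2H-quinolizin-9-yl]propanal | CC1=CN2CCC[C@@H](CCC=O)[C@@H]2CC1=O | intermediate
27 | (9R,9aS)-9-(but-3-en-1-yl)-3-methyl-1,6,7,8,9,9a-hexahydro-2H-quinolizin-2-one | CC1=CN2CCC[C@@H](CCC=C)[C@@H]2CC1=O | intermediate
28 | lithium (9R,9aR)-9-(but-3-en-1-yl)-3-methyl-6,7,8,9-tetrahydro-9aH-quinolizin-2-olate (C1=C2 enolate of 27) | CC1=CN2CCC[C@@H](CCC=C)[C@@H]2C=C1O[Li] | intermediate
29 | (1S,9R,9aR)-9-(but-3-en-1-yl)-3-methyl-1-{(2E)-5-[(9S,9aR)-3-methyl-2-oxo-1,6,7,8,9,9a-hexahydro-2H-quinolizin-9-yl]pent-2-en-1-yl}-1,6,7,8,9,9a-hexahydro-2H-quinolizin-2-one | CC1=CN2CCC[C@H](CC/C=C/C[C@@H]3C(=O)C(C)=CN4CCC[C@@H](CCC=C)[C@H]34)[C@H]2CC1=O | intermediate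
30 | 3-bromoprop-1-ene (allyl bromide) | C=CCBr | starting material
31 | lithium C1=C2 enolate of the unsubstituted (half A) ring of 29 | CC1=CN2CCC[C@H](CC/C=C/C[C@@H]3C(=O)C(C)=CN4CCC[C@@H](CCC=C)[C@H]34)[C@H]2C=C1O[Li] | intermediate
32 | (1S,9R,9aR)-9-(but-3-en-1-yl)-3-methyl-1-{(2E)-5-[(1R,9S,9aS)-3-methyl-2-oxo-1-(prop-2-en-1-yl)-1,6,7,8,9,9a-hexahydro-2H-quinolizin-9-yl]pent-2-en-1-yl}-1,6,7,8,9,9a-hexahydro-2H-quinolizin-2-one | CC1=CN2CCC[C@H](CC/C=C/C[C@@H]3C(=O)C(C)=CN4CCC[C@@H](CCC=C)[C@H]34)[C@H]2[C@@H](CC=C)C1=O | intermediate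
33 | (1R,9S,9aS,1'S,9'R,9a'R)-3,4,3',4'-tetradehydropetrosin A with an (E)-CH=CH in each bridge (C1–CH2–CH=CH–CH2–CH2–C9 of the other half; the metathesis alkene may be E/Z) | CC1=CN2CCC[C@@H]3CC/C=C/C[C@@H]4C(=O)C(C)=CN5CCC[C@@H](CC/C=C/C[C@@H](C1=O)[C@H]32)[C@H]45 | intermediate
34 | (1R,9S,9aS,1'S,9'R,9a'R)-3,4,3',4'-tetradehydropetrosin A (two 3-methyl-hexahydroquinolizin-2-one units, C1 of each joined to C9 of the other by (CH2)5) | CC1=CN2CCC[C@@H]3CCCCC[C@@H]4C(=O)C(C)=CN5CCC[C@@H](CCCCC[C@@H](C1=O)[C@H]32)[C@H]45 | intermediate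
35 | bis(lithium enolate) of petrosin A (C2=C3 and C2'=C3' enolates) | CC=1CN2CCC[C@@H]3CCCCC[C@@H]4C(O[Li])=C(C)CN5CCC[C@@H](CCCCC[C@@H](C=1O[Li])[C@H]32)[C@H]45 | intermediate
36 | petrosin A (1R,3R,9S,9aS,1'S,3'S,9'R,9a'R; meso) | C[C@@H]1CN2CCC[C@@H]3CCCCC[C@@H]4C(=O)[C@@H](C)CN5CCC[C@@H](CCCCC[C@@H](C1=O)[C@H]32)[C@H]45 | target

**Totals**
Total step count: 22.
Longest linear sequence: 14 steps (1, 3–10, 18–22; the path through step 2 is equally long).

**Three steps most likely to fail**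

Step 7 (and its mirror image, step 15). The amide acetal may aminomethylenate the wrong α-carbon (C1) or stall at the N-formamidine stage. Fallback: from 12, N-formylation with ethyl formate (reflux) gives (2R,3R)-3-[2-(1,3-dioxolan-2-yl)ethyl]-2-(2-oxobutyl)piperidine-1-carbaldehyde F1. KOt-Bu in THF/t-BuOH then closes ring A by an intramolecular aldol-type (Camps-type) condensation of the ethyl-side enolate onto the formamide with loss of water, which comes back to the route at 14. In series B the same two operations lead from 23 through (2S,3S)-3-[2-(1,3-dioxolan-2-yl)ethyl]-2-(2-oxobutyl)piperidine-1-carbaldehyde F2 to 25.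

Step 20. The macrocyclisation competes with oligomerisation and with ring closure onto the internal bridge alkene (eight-membered rings with loss of half of the molecule). Fallback: from 29 (which also bypasses step 19), cross-metathesis of the butenyl group with 2 (second-generation Hoveyda–Grubbs catalyst, CH2Cl2, 40 °C, stopped once the terminal alkene is consumed) gives (1S,9R,9aR)-9-[(3E)-5-bromopent-3-en-1-yl]-3-methyl-1-{(2E)-5-[(9S,9aR)-3-methyl-2-oxo-1,6,7,8,9,9a-hexahydro-2H-quinolizin-9-yl]pent-2-en-1-yl}-1,6,7,8,9,9a-hexahydro-2H-quinolizin-2-one F3. Slow addition of F3 to LiN(SiMe3)2 in THF at high dilution (−78 → −20 °C) closes the ring by intramolecular axial C1-alkylation of the half A enolate, which comes back to the route at 33.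

Step 22. The vinylogous amides may resist hydride, or the saturated ketone may be over-reduced or epimerised at C9a. Fallback: from 34, hydrogenation over PtO2 in AcOH (H2, 4 bar) reduces both vinylogous amides completely to the macrocyclic bis(amino alcohol) (2,2'-dihydroxy analogue of petrosin A, C2/C3 epimers) F4. Swern oxidation ((COCl)2, DMSO, Et3N, −78 °C) followed by K2CO3/MeOH equilibration of C3/C3' comes back to the route at 36.

**Further compounds**
F1 | step 7 | (2R,3R)-3-[2-(1,3-dioxolan-2-yl)ethyl]-2-(2-oxobutyl)piperidine-1-carbaldehyde | CCC(=O)C[C@H]1N(C=O)CCC[C@@H]1CCC2OCCO2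
F2 | step 7 | (2S,3S)-3-[2-(1,3-dioxolan-2-yl)ethyl]-2-(2-oxobutyl)piperidine-1-carbaldehyde | CCC(=O)C[C@@H]1N(C=O)CCC[C@H]1CCC2OCCO2
F3 | step 20 | (1S,9R,9aR)-9-[(3E)-5-bromopent-3-en-1-yl]-3-methyl-1-{(2E)-5-[(9S,9aR)-3-methyl-2-oxo-1,6,7,8,9,9a-hexahydro-2H-quinolizin-9-yl]pent-2-en-1-yl}-1,6,7,8,9,9a-hexahydro-2H-quinolizin-2-one | CC1=CN2CCC[C@H](CC/C=C/C[C@@H]3C(=O)C(C)=CN4CCC[C@@H](CC/C=C/CBr)[C@H]34)[C@H]2CC1=O
F4 | step 22 | macrocyclic bis(amino alcohol): (1R,9S,9aS,1'S,9'R,9a'R)-2,2'-dihydroxy analogue of petrosin A (C2/C3 and C2'/C3' epimers) | CC1CN2CCC[C@@H]3CCCCC[C@@H]4C(O)C(C)CN5CCC[C@@H](CCCCC[C@@H](C1O)[C@H]32)[C@H]45
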